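**Plan**

- Retrosynthesis: the four O–benzyl bonds of a tetrabenzyl ether of the target are cut first. Then come the C1–C2 bond of ring C (Claisen), the C4–C5 bond of the side chain (acetoacetate dianion acylation), the ring B O–CH2 bond (Williamson) and the ring A–O–ring B aryl C–O bond (Ullmann). The ring B oxygen that will carry ring C is masked as an aldehyde.
- Enabling feature: in ring C the ether-bearing C1 lies between the hydroxylated C2 and C6, with the third hydroxyl on C4. This is the oxygen pattern of a 6-aryloxy-3,5-dioxohexanoate closed head to tail, so ring C can be grown around an oxygen that already sits on an sp3 carbon.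
- Forward: rings A and B are bought as arenes and joined first, and the ring B aldehyde is turned into a phenol. The six-carbon chain is then put on that oxygen in two pieces (two carbons, then four). Ring C is the only ring made and closes in the penultimate step; hydrogenolysis ends the route.
- Stereochemistry: the target has no stereocentre, so none has to be set or preserved.

Key step: step 6

Remark: ring A is the terminal 3,5-dioxygenated phenoxy ring, ring B the central ring and ring C the 2,4,6-trihydroxyphenyl ring. Compounds 11 and 12 are drawn as keto forms although they should exist largely as enols or enolates.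

**Route**

Step 1
Reactants: 1 3,5-bis(benzyloxy)benzaldehyde
Product: 2 3,5-bis(benzyloxy)-2-bromobenzaldehyde
Conditions: NBS (1.05 equiv), MeCN, 0 °C to rt, dark
Reagents that add atoms: N-bromosuccinimide, O=C1CCC(=O)N1Br
Why: Electrophilic aromatic bromination of a 3,5-dialkoxybenzaldehyde should go to C2, which is ortho to one ether and para to the other, rather than to the more crowded C4 between the two ethers, and one equivalent of NBS under ionic conditions leaves the benzylic positions alone.

Step 2
Reactants: 2 3,5-bis(benzyloxy)-2-bromobenzaldehyde, 3 3,5-bis(benzyloxy)phenol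
Product: 4 3,5-bis(benzyloxy)-2-[3,5-bis(benzyloxy)phenoxy]benzaldehyde
Conditions: CuI (10 mol %), picolinic acid (20 mol %), K3PO4 (2 equiv), DMSO, 90 °C, Ar
Reagents that add atoms: none
Why: This is an Ullmann diaryl ether coupling in which the picolinate complex of monovalent copper is suited to ortho-substituted aryl bromides, the ortho formyl group assists insertion into the C–Br bond, and the unhindered phenol 3 serves as nucleophile.

Step 3
Reactants: 4 3,5-bis(benzyloxy)-2-[3,5-bis(benzyloxy)phenoxy]benzaldehyde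
Product: 6 3,5-bis(benzyloxy)-2-[3,5-bis(benzyloxy)phenoxy]phenol, via aryl formate 5 (not isolated)
Conditions: mCPBA (1.3 equiv), CH2Cl2, 0 °C to rt; then K2CO3 (0.2 equiv), MeOH/THF, rt
Reagents that add atoms: 3-chloroperoxybenzoic acid (mCPBA), OOC(=O)c1cccc(Cl)c1
Why: In this Baeyer–Villiger (Dakin-type) oxidation the ortho aryloxy group should make the aryl group migrate in preference to hydride, giving the aryl formate, which mild methanolysis converts into the phenol while benzyl and diaryl ethers are inert to both reagents.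

Step 4
Reactants: 6 3,5-bis(benzyloxy)-2-[3,5-bis(benzyloxy)phenoxy]phenol, 7 2-bromo-N-methoxy-N-methylacetamide
Product: 8 2-{3,5-bis(benzyloxy)-2-[3,5-bis(benzyloxy)phenoxy]phenoxy}-N-methoxy-N-methylacetamide
Conditions: K2CO3 (2 equiv), DMF, rt to 50 °C
Reagents that add atoms: none
Why: In a Williamson ether synthesis the phenoxide of 6 displaces bromide from the primary alpha-bromo amide by an SN2 reaction, which places the future C1 of ring C as a CH2 group on the hindered oxygen before any ring is built.

Step 5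
Reactants: 8 2-{3,5-bis(benzyloxy)-2-[3,5-bis(benzyloxy)phenoxy]phenoxy}-N-methoxy-N-methylacetamide, 9 methyl acetoacetate
Product: 11 methyl 6-{3,5-bis(benzyloxy)-2-[3,5-bis(benzyloxy)phenoxy]phenoxy}-3,5-dioxohexanoate, via dilithiated methyl acetoacetate 10 (not isolated)
Conditions: 9 (3 equiv), LDA (6 equiv, commercial solution), THF, 0 °C; then 8, −78 to 0 °C; 1 M HCl quench
Reagents that add atoms: none
Why: The acetoacetate dianion is acylated at its terminal (gamma) carbon, and an N-methoxy-N-methylamide as acyl donor resists over-addition, so the reaction should stop at the 3,5-dioxo ester.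

Step 6
Reactants: 11 methyl 6-{3,5-bis(benzyloxy)-2-[3,5-bis(benzyloxy)phenoxy]phenoxy}-3,5-dioxohexanoate
Product: 13 2-{3,5-bis(benzyloxy)-2-[3,5-bis(benzyloxy)phenoxy]phenoxy}benzene-1,3,5-triol, via cyclohexane-1,3,5-trione tautomer 12 (not isolated)
Conditions: NaOMe (5 equiv), degassed MeOH/THF, 65 °C, Ar; then 1 M HCl, 0 °C
Reagents that add atoms: none
Why: Methoxide reversibly deprotonates the aryloxy-bearing chain carbon C6, which is acidified by the adjacent ketone and the aryloxy group, and this carbanion adds to the ester carbonyl and expels methoxide, forming the C1–C2 bond of ring C in an intramolecular Claisen condensation. The closest known reaction type is the alkoxide-mediated Claisen (Dieckmann-type) cyclisation of 5-oxo, 3,5-dioxo and 3,5,7-trioxo esters to cyclohexane-1,3-diones and phloroglucinols, the laboratory counterpart of polyketide ring formation. Ring C closes in a 6-(enolendo)-exo-trig mode to trione 12, which should enolise at once to the aromatic triol and remain as its phenoxide until the acidic quench, so the closure is not reversed. No stereocentre is formed. The selectivity required is C-acylation in preference to O-acylation, which would give a 6-(aryloxymethyl)-4-hydroxy-2-pyrone. It is secured because a triketide chain has no aldol route to a six-membered ring, because the pyrone re-opens under methoxide whereas the phloroglucinol phenoxide does not, and because the crowded ether oxygen is already in place so no aryl–oxygen bond has to be made at this stage.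

Step 7
Reactants: 13 2-{3,5-bis(benzyloxy)-2-[3,5-bis(benzyloxy)phenoxy]phenoxy}benzene-1,3,5-triol
Product: 14 triphloroethol A, 2-[2-(3,5-dihydroxyphenoxy)-3,5-dihydroxyphenoxy]benzene-1,3,5-triol
Conditions: H2 (1 atm), 10% Pd/C, EtOAc/MeOH, rt; filtration and concentration under Ar
Reagents that add atoms: none
Why: Catalytic hydrogenolysis over Pd/C cleaves the four benzylic C–O bonds under neutral conditions and should leave the diaryl ethers and the three phloroglucinol rings untouched, releasing the air-sensitive heptaphenol with toluene as the only by-product.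

**Compound list**

1 | 3,5-bis(benzyloxy)benzaldehyde | O=Cc1cc(OCc2ccccc2)cc(OCc2ccccc2)c1 | starting material
2 | 3,5-bis(benzyloxy)-2-bromobenzaldehyde | O=Cc1cc(OCc2ccccc2)cc(OCc2ccccc2)c1Br | intermediate
3 | 3,5-bis(benzyloxy)phenol | Oc1cc(OCc2ccccc2)cc(OCc2ccccc2)c1 | starting material
4 | 3,5-bis(benzyloxy)-2-[3,5-bis(benzyloxy)phenoxy]benzaldehyde | O=Cc1cc(OCc2ccccc2)cc(OCc2ccccc2)c1Oc1cc(OCc2ccccc2)cc(OCc2ccccc2)c1 | intermediate
5 | 3,5-bis(benzyloxy)-2-[3,5-bis(benzyloxy)phenoxy]phenyl formate (not isolated) | O=COc1cc(OCc2ccccc2)cc(OCc2ccccc2)c1Oc1cc(OCc2ccccc2)cc(OCc2ccccc2)c1 | intermediate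
6 | 3,5-bis(benzyloxy)-2-[3,5-bis(benzyloxy)phenoxy]phenol | Oc1cc(OCc2ccccc2)cc(OCc2ccccc2)c1Oc1cc(OCc2ccccc2)cc(OCc2ccccc2)c1 | intermediate
7 | 2-bromo-N-methoxy-N-methylacetamide | CON(C)C(=O)CBr | starting material
8 | 2-{3,5-bis(benzyloxy)-2-[3,5-bis(benzyloxy)phenoxy]phenoxy}-N-methoxy-N-methylacetamide | CON(C)C(=O)COc1cc(OCc2ccccc2)cc(OCc2ccccc2)c1Oc1cc(OCc2ccccc2)cc(OCc2ccccc2)c1 | intermediate
9 | methyl acetoacetate | COC(=O)CC(C)=O | starting material
10 | dilithiated methyl acetoacetate (dianion, not isolated) | [Li+].[Li+].COC(=O)[CH-]C(=O)[CH2-] | intermediate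
11 | methyl 6-{3,5-bis(benzyloxy)-2-[3,5-bis(benzyloxy)phenoxy]phenoxy}-3,5-dioxohexanoate | COC(=O)CC(=O)CC(=O)COc1cc(OCc2ccccc2)cc(OCc2ccccc2)c1Oc1cc(OCc2ccccc2)cc(OCc2ccccc2)c1 | intermediate
12 | 2-{3,5-bis(benzyloxy)-2-[3,5-bis(benzyloxy)phenoxy]phenoxy}cyclohexane-1,3,5-trione (not isolated) | O=C1CC(=O)C(Oc2cc(OCc3ccccc3)cc(OCc3ccccc3)c2Oc2cc(OCc3ccccc3)cc(OCc3ccccc3)c2)C(=O)C1 | intermediate
13 | 2-{3,5-bis(benzyloxy)-2-[3,5-bis(benzyloxy)phenoxy]phenoxy}benzene-1,3,5-triol | Oc1cc(O)c(Oc2cc(OCc3ccccc3)cc(OCc3ccccc3)c2Oc2cc(OCc3ccccc3)cc(OCc3ccccc3)c2)c(O)c1 | intermediate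
14 | triphloroethol A | Oc1cc(O)cc(Oc2c(O)cc(O)cc2Oc2c(O)cc(O)cc2O)c1 | target

Total step count: 7
Longest linear sequence: 7 steps (1 to 14)

**Steps most likely to fail**

Step 6. The chain may close through oxygen to the 4-hydroxy-2-pyrone and fail to re-open, methoxide may cleave the 1,3-diketone by retro-Claisen attack, or the phenoxide of the product may oxidise in air. The fallback brings ring C in as a finished arene instead of building it. Setting out from phenol 6, a second Ullmann coupling with bromide 2 (CuI, picolinic acid, K3PO4, DMSO, 90 °C) should give 3,5-bis(benzyloxy)-2-{3,5-bis(benzyloxy)-2-[3,5-bis(benzyloxy)phenoxy]phenoxy}benzaldehyde F1. Baeyer–Villiger oxidation with mCPBA in CH2Cl2 should then give 3,5-bis(benzyloxy)-2-{3,5-bis(benzyloxy)-2-[3,5-bis(benzyloxy)phenoxy]phenoxy}phenyl formate F2, which is not isolated. Its methanolysis (K2CO3, MeOH/THF) should give 3,5-bis(benzyloxy)-2-{3,5-bis(benzyloxy)-2-[3,5-bis(benzyloxy)phenoxy]phenoxy}phenol F3. Hydrogenolysis of all six benzyl ethers (H2, Pd/C, EtOAc/MeOH) comes back to the route at 14.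

Step 2. Insertion of monovalent copper into the C–Br bond, which is flanked by a formyl and a benzyloxy group, may be slow enough that protodebromination or condensation of the electron-rich phenoxide with the aldehyde takes over. The fallback reverses the roles of the two rings, so that ring B is the hindered phenol and ring A the unhindered bromide; it also avoids steps 1 and 3. Setting out from phenol 3, magnesium-mediated ortho-formylation (MgCl2, Et3N, paraformaldehyde, MeCN, reflux) should give 2,4-bis(benzyloxy)-6-hydroxybenzaldehyde F4. Protection (MOMCl, i-Pr2NEt, CH2Cl2) should give 2,4-bis(benzyloxy)-6-(methoxymethoxy)benzaldehyde F5. Dakin-type oxidation with mCPBA, strongly favoured here by two ortho and one para oxygen, should give 2,4-bis(benzyloxy)-6-(methoxymethoxy)phenyl formate F6, which is not isolated, and methanolysis (K2CO3, MeOH) then 2,4-bis(benzyloxy)-6-(methoxymethoxy)phenol F7. Ullmann coupling of F7 with commercial 1,3-bis(benzyloxy)-5-bromobenzene (CuI, picolinic acid, K3PO4, DMSO, 90 °C) should give 1,5-bis(benzyloxy)-2-[3,5-bis(benzyloxy)phenoxy]-3-(methoxymethoxy)benzene F8. Acetal cleavage (HCl, MeOH/THF, 40 °C) comes back to the route at 6.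

Step 5. The strongly basic dianion may deprotonate the aryloxy-substituted methylene of 8 instead of adding to the amide, or the amide may lose its N-methoxy group under base, so that 8 is returned or degraded. The fallback replaces the dianion by a less basic masked acetoacetate and unveils the ester thermally. Setting out from amide 8, the lithium dienolate of commercial 2,2,6-trimethyl-4H-1,3-dioxin-4-one (LiHMDS, THF, −78 °C) should be acylated at its methyl carbon to give 6-(3-{3,5-bis(benzyloxy)-2-[3,5-bis(benzyloxy)phenoxy]phenoxy}-2-oxopropyl)-2,2-dimethyl-4H-1,3-dioxin-4-one F9. Heating F9 with MeOH in toluene (110 °C) should release acetone and an acylketene that methanol captures, which comes back to the route at 11.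

**Further compounds**

F1 | step 6 | 3,5-bis(benzyloxy)-2-{3,5-bis(benzyloxy)-2-[3,5-bis(benzyloxy)phenoxy]phenoxy}benzaldehyde | O=Cc1cc(OCc2ccccc2)cc(OCc2ccccc2)c1Oc1cc(OCc2ccccc2)cc(OCc2ccccc2)c1Oc1cc(OCc2ccccc2)cc(OCc2ccccc2)c1
F2 | step 6 | 3,5-bis(benzyloxy)-2-{3,5-bis(benzyloxy)-2-[3,5-bis(benzyloxy)phenoxy]phenoxy}phenyl formate | O=COc1cc(OCc2ccccc2)cc(OCc2ccccc2)c1Oc1cc(OCc2ccccc2)cc(OCc2ccccc2)c1Oc1cc(OCc2ccccc2)cc(OCc2ccccc2)c1
F3 | step 6 | 3,5-bis(benzyloxy)-2-{3,5-bis(benzyloxy)-2-[3,5-bis(benzyloxy)phenoxy]phenoxy}phenol | Oc1cc(OCc2ccccc2)cc(OCc2ccccc2)c1Oc1cc(OCc2ccccc2)cc(OCc2ccccc2)c1Oc1cc(OCc2ccccc2)cc(OCc2ccccc2)c1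
F4 | step 2 | 2,4-bis(benzyloxy)-6-hydroxybenzaldehyde | O=Cc1c(O)cc(OCc2ccccc2)cc1OCc1ccccc1
F5 | step 2 | 2,4-bis(benzyloxy)-6-(methoxymethoxy)benzaldehyde | O=Cc1c(OCOC)cc(OCc2ccccc2)cc1OCc1ccccc1
F6 | step 2 | 2,4-bis(benzyloxy)-6-(methoxymethoxy)phenyl formate | O=COc1c(OCOC)cc(OCc2ccccc2)cc1OCc1ccccc1
F7 | step 2 | 2,4-bis(benzyloxy)-6-(methoxymethoxy)phenol | Oc1c(OCOC)cc(OCc2ccccc2)cc1OCc1ccccc1
F8 | step 2 | 1,5-bis(benzyloxy)-2-[3,5-bis(benzyloxy)phenoxy]-3-(methoxymethoxy)benzene | COCOc1cc(OCc2ccccc2)cc(OCc2ccccc2)c1Oc1cc(OCc2ccccc2)cc(OCc2ccccc2)c1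
F9 | step 5 | 6-(3-{3,5-bis(benzyloxy)-2-[3,5-bis(benzyloxy)phenoxy]phenoxy}-2-oxopropyl)-2,2-dimethyl-4H-1,3-dioxin-4-one | CC1(C)OC(=O)C=C(CC(=O)COc2cc(OCc3ccccc3)cc(OCc3ccccc3)c2Oc2cc(OCc3ccccc3)cc(OCc3ccccc3)c2)O1
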